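**Plan**

- Retrosynthetic cuts, in order: C8–prenyl (dearomative allylation); C8–CH2 of the lavandulyl group (sp2–sp3 coupling); C3–C4 of the pyranone (intramolecular hydroacylation); ring C–CHO and ring C–iodine; O1–C2 (etherification). This leads back to 5,7-dihydroxy-4-phenylcoumarin, (S)-but-3-en-2-ol, (R)-lavandulol and prenyl acetate.
- Enabling feature: the pyranone is a 3-methylchroman-4-one whose ketone carbon C4 sits on ring carbon C4a next to the O1-bearing carbon C8a, and whose C3 methyl is the hydrogen-capped end of a vinyl group on C2. An ortho-formyl aryl (R)-but-3-en-2-yl ether therefore isomerises to it with no added atoms.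
- Forward logic: etherifying the coumarin 7-OH first fixes which oxygen becomes O1. Reduction and methanolysis of the purchased lactone ring set the benzylic centre and make the two free ring positions equivalent, so formylation and iodination need no regiocontrol. Two methoxymethyl groups are helpers for the carbene step and are removed in step 9.
- Ring order: benzene ring from the start; pyranone ring in step 6; lavandulyl group in step 8; dearomatisation of the carbocycle at C8 in step 10; ester hydrolysis last.
- Stereochemistry: C2 from (S)-but-3-en-2-ol with inversion; the benzylic centre from ligand-controlled CuH reduction; C3 in the key step (cis to C2, substrate plus catalyst control); the lavandulyl centre from (R)-lavandulol; C8 from ligand-controlled palladium allylation.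

Key step: step 6

Assumption: (R)-(−)-lavandulol is taken as a purchasable chiral-pool alcohol, and the named antipodes of the chiral ligands are those expected to give the stated configurations; each would be exchanged for its mirror image if a model run shows the opposite sense. The matched antipode of the triazolium catalyst is assigned by a model run.

**Route**

Step 1
Reactants: 1 5,7-dihydroxy-4-phenyl-2H-chromen-2-one (5,7-dihydroxy-4-phenylcoumarin); 2 (S)-but-3-en-2-ol
Product: 3 7-[(2R)-but-3-en-2-yloxy]-5-hydroxy-4-phenyl-2H-chromen-2-one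
Conditions: PPh3, DIAD, THF, 0 °C → rt
Reagents that add atoms: none
Why: Mitsunobu etherification should take place at the 7-OH, which is the more acidic phenol (para-quinoid conjugation with the enoate) and is unhindered, whereas the 5-OH is shielded by the peri phenyl group; SN2 displacement inverts the secondary allylic carbinol, so the (S)-alcohol gives the (R)-ether that becomes C2.

Step 2
Reactants: 3 7-[(2R)-but-3-en-2-yloxy]-5-hydroxy-4-phenyl-2H-chromen-2-one
Product: 5 methyl (3S)-3-{4-[(2R)-but-3-en-2-yloxy]-2,6-dihydroxyphenyl}-3-phenylpropanoate, via dihydrocoumarin lactone 4 (not isolated)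
Conditions: Cu(OAc)2·H2O (cat.), (S)-DTBM-SEGPHOS (cat.), HSiMe(OEt)2 (3 equiv), toluene, 0 °C → rt; then MeOH, K2CO3 (cat.), rt
Reagents that add atoms: methanol, CO
Why: Asymmetric CuH conjugate reduction of a 4-arylcoumarin, in which the ligated hydride should add to C4 of the electron-poor enoate much faster than it hydrometalates the isolated vinyl group, the ligand selects the face that gives 4S, the silyl ketene acetal resists over-reduction until the methanol quench, and carbonate-catalysed methanolysis then opens the aryl lactone and frees the silylated phenol.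

Step 3
Reactants: 5 methyl (3S)-3-{4-[(2R)-but-3-en-2-yloxy]-2,6-dihydroxyphenyl}-3-phenylpropanoate
Product: 6 methyl (3S)-3-{4-[(2R)-but-3-en-2-yloxy]-3-formyl-2,6-dihydroxyphenyl}-3-phenylpropanoate
Conditions: POCl3, DMF, MeCN, 0 °C → rt; then H2O
Reagents that add atoms: N,N-dimethylformamide, CN(C)C=O; water, O
Why: Vilsmeier–Haack formylation of a phloroglucinol nucleus, in which the two free ring positions are constitutionally equivalent once the lactone is open, so either gives the same aldehyde, and the first formyl group deactivates the ring toward a second.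

Step 4
Reactants: 6 methyl (3S)-3-{4-[(2R)-but-3-en-2-yloxy]-3-formyl-2,6-dihydroxyphenyl}-3-phenylpropanoate
Product: 7 methyl (3S)-3-{4-[(2R)-but-3-en-2-yloxy]-3-formyl-2,6-dihydroxy-5-iodophenyl}-3-phenylpropanoate
Conditions: NIS (1.0 equiv), MeCN, 0 °C
Reagents that add atoms: N-iodosuccinimide, O=C1CCC(=O)N1I
Why: Electrophilic aromatic iodination at the only remaining ring CH, which is ortho or para to three oxygen substituents and should react far faster than the isolated vinyl group.

Step 5
Reactants: 7 methyl (3S)-3-{4-[(2R)-but-3-en-2-yloxy]-3-formyl-2,6-dihydroxy-5-iodophenyl}-3-phenylpropanoate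
Product: 8 methyl (3S)-3-{4-[(2R)-but-3-en-2-yloxy]-3-formyl-5-iodo-2,6-bis(methoxymethoxy)phenyl}-3-phenylpropanoate
Conditions: MOMCl, i-Pr2NEt, Bu4NI (cat.), CH2Cl2, 0 °C → 40 °C
Reagents that add atoms: chloromethyl methyl ether, COCCl
Why: O-alkylation of both phenols as methoxymethyl acetals removes the acidic protons that would quench the carbene catalyst in step 6 and the organozinc reagent in step 8, and leaves an aldehyde flanked only by ether oxygens.

Step 6
Reactants: 8 methyl (3S)-3-{4-[(2R)-but-3-en-2-yloxy]-3-formyl-5-iodo-2,6-bis(methoxymethoxy)phenyl}-3-phenylpropanoate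
Product: 9 methyl (3S)-3-[(2R,3S)-8-iodo-5,7-bis(methoxymethoxy)-2,3-dimethyl-4-oxochroman-6-yl]-3-phenylpropanoate
Conditions: N-mesityl cis-aminoindanol-derived triazolium chloride (20 mol %, matched enantiomer), DBU (15 mol %), 1,4-dioxane, 80 °C, argon
Reagents that add atoms: none
Why: The carbene adds to the aldehyde to give the nucleophilic hydroxy-enamine (acyl-anion equivalent), whose carbon bonds to the internal vinyl carbon while its enol O–H is passed to the terminal CH2 in one concerted, asynchronous five-centre (Conia-ene-like) transition state, after which the adduct collapses to the C4 ketone and releases the carbene. The closest known reaction type is the triazolylidene-catalysed intramolecular hydroacylation of unactivated olefins, by which 2-allyloxybenzaldehydes give 3-methylchroman-4-ones. The pyranone ring closes in the 6-exo-trig mode on the internal alkene carbon, and the terminal carbon becomes the C3 methyl group. C3 is set under control of the C2 stereocentre: with the C2 methyl pseudo-equatorial and the vinyl CH2 turned toward the enol O–H, the new C–C bond should form on the alkene face that places the incipient C3 methyl cis to the C2 methyl (2R,3S), and the chiral triazolium is used as the antipode that reinforces this preference. The step needs chemoselectivity for the butenyl alkene, secured because only it can reach the acyl carbon through a six-membered ring, and retention of the kinetic cis product, secured by keeping DBU below the azolium loading so that almost no free amidine remains to epimerise C3. The two ortho substituents twist the hydroxy-enamine out of the arene plane, which is the geometry the in-plane six-membered closure requires, and neither the aryl iodide, the acetals nor the ester should react with the carbene.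

Step 7
Reactants: 10 (R)-lavandulol [(2R)-5-methyl-2-(prop-1-en-2-yl)hex-4-en-1-ol]
Product: 11 (R)-lavandulyl iodide [(5R)-5-(iodomethyl)-2,6-dimethylhepta-2,6-diene]
Conditions: I2, PPh3, imidazole, CH2Cl2, 0 °C → rt
Reagents that add atoms: iodine, [I][I]
Why: Appel-type iodination of the primary homoallylic alcohol by SN2 at the CH2 group, which leaves the adjacent stereocentre untouched.

Step 8
Reactants: 9 methyl (3S)-3-[(2R,3S)-8-iodo-5,7-bis(methoxymethoxy)-2,3-dimethyl-4-oxochroman-6-yl]-3-phenylpropanoate; 11 (R)-lavandulyl iodide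
Product: 13 methyl (3S)-3-[(2R,3S)-5,7-bis(methoxymethoxy)-2,3-dimethyl-8-[(2S)-5-methyl-2-(prop-1-en-2-yl)hex-4-en-1-yl]-4-oxochroman-6-yl]-3-phenylpropanoate, via (R)-lavandulylzinc iodide 12 (not isolated)
Conditions: 11, Zn dust, LiCl, THF, 40 °C; then 9, Pd(OAc)2 (cat.), SPhos (cat.), THF, rt → 45 °C
Reagents that add atoms: none
Why: Negishi sp3–sp2 cross-coupling, in which zinc inserts into the primary C–iodine bond, the alkylzinc iodide tolerates ketone, ester and acetals and is too weakly basic to epimerise C3, the bulky biaryl phosphine drives coupling at the di-ortho-oxygenated aryl iodide, the lavandulyl centre β to the metal is carried through unchanged (its descriptor becomes S by priority only), and doing this after ring closure keeps zerovalent palladium away from an allylic aryl ether.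

Step 9
Reactants: 13 methyl (3S)-3-[(2R,3S)-5,7-bis(methoxymethoxy)-2,3-dimethyl-8-[(2S)-5-methyl-2-(prop-1-en-2-yl)hex-4-en-1-yl]-4-oxochroman-6-yl]-3-phenylpropanoate
Product: 14 methyl (3S)-3-[(2R,3S)-5,7-dihydroxy-2,3-dimethyl-8-[(2S)-5-methyl-2-(prop-1-en-2-yl)hex-4-en-1-yl]-4-oxochroman-6-yl]-3-phenylpropanoate
Conditions: HCl (1.25 M in MeOH), 0 °C → rt; NaHCO3 quench
Reagents that add atoms: none
Why: Acid-catalysed transacetalisation to methanol removes both methoxymethyl groups (the one on O5 assisted by the neighbouring C4 carbonyl), the methyl ester is degenerate in methanol, and dilute acid at or below room temperature should neither protonate the isopropenyl and trisubstituted alkenes nor enolise C3 at a competitive rate.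

Step 10
Reactants: 14 methyl (3S)-3-[(2R,3S)-5,7-dihydroxy-2,3-dimethyl-8-[(2S)-5-methyl-2-(prop-1-en-2-yl)hex-4-en-1-yl]-4-oxochroman-6-yl]-3-phenylpropanoate; 15 prenyl acetate (3-methylbut-2-en-1-yl acetate)
Product: 16 methyl (3S)-3-[(2R,3S,8S)-5-hydroxy-2,3-dimethyl-8-(3-methylbut-2-en-1-yl)-8-[(2S)-5-methyl-2-(prop-1-en-2-yl)hex-4-en-1-yl]-4,7-dioxo-3,4,7,8-tetrahydro-2H-chromen-6-yl]-3-phenylpropanoate
Conditions: Pd2(dba)3 (cat.), (1S,2S)-N,N'-bis[2-(diphenylphosphino)benzoyl]cyclohexane-1,2-diamine (cat.), Et3N, THF, 0 °C → rt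
Reagents that add atoms: none
Why: Palladium-catalysed asymmetric allylic dearomatisation (Tsuji–Trost), in which the 7-phenoxide attacks the π-prenyl–Pd intermediate through C8 at the unsubstituted allyl terminus, O-prenylation is reversible under the catalyst while C8-alkylation is driven by formation of the acidic enolised β-diketone, the chiral ligand pocket selects the arene face that gives 8S because the resident stereocentres are remote, and C8 with its primary alkyl group is less hindered than C6 with its secondary benzylic group.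

Step 11
Reactants: 16 methyl ester of the target
Product: 17 (3S)-3-[(2R,3S,8S)-5-hydroxy-2,3-dimethyl-8-(3-methylbut-2-en-1-yl)-8-[(2S)-5-methyl-2-(prop-1-en-2-yl)hex-4-en-1-yl]-4,7-dioxo-3,4,7,8-tetrahydro-2H-chromen-6-yl]-3-phenylpropanoic acid (CNP0150579.2)
Conditions: Me3SnOH, 1,2-dichloroethane, 70 °C; then 1 M HCl
Reagents that add atoms: trimethyltin hydroxide, C[Sn](C)(C)O
Why: Trimethyltin hydroxide should cleave the unhindered methyl ester under nearly neutral conditions, which avoids hydroxide-induced epimerisation at C3 and retro-oxa-Michael opening of the pyranone.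

**Compound list**

1 | 5,7-dihydroxy-4-phenyl-2H-chromen-2-one | O=C1C=C(c2ccccc2)c2c(O)cc(O)cc2O1 | starting material
2 | (S)-but-3-en-2-ol | C=C[C@H](C)O | starting material
3 | 7-[(2R)-but-3-en-2-yloxy]-5-hydroxy-4-phenyl-2H-chromen-2-one | O=C1C=C(c2ccccc2)c2c(O)cc(O[C@H](C)C=C)cc2O1 | intermediate
4 | (4S)-7-[(2R)-but-3-en-2-yloxy]-5-hydroxy-4-phenylchroman-2-one (not isolated) | O=C1C[C@@H](c2ccccc2)c2c(O)cc(O[C@H](C)C=C)cc2O1 | intermediate
5 | methyl (3S)-3-{4-[(2R)-but-3-en-2-yloxy]-2,6-dihydroxyphenyl}-3-phenylpropanoate | COC(=O)C[C@@H](c1ccccc1)c1c(O)cc(O[C@H](C)C=C)cc1O | intermediate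
6 | methyl (3S)-3-{4-[(2R)-but-3-en-2-yloxy]-3-formyl-2,6-dihydroxyphenyl}-3-phenylpropanoate | COC(=O)C[C@@H](c1ccccc1)c1c(O)cc(O[C@H](C)C=C)c(C=O)c1O | intermediate
7 | methyl (3S)-3-{4-[(2R)-but-3-en-2-yloxy]-3-formyl-2,6-dihydroxy-5-iodophenyl}-3-phenylpropanoate | COC(=O)C[C@@H](c1ccccc1)c1c(O)c(I)c(O[C@H](C)C=C)c(C=O)c1O | intermediate
8 | methyl (3S)-3-{4-[(2R)-but-3-en-2-yloxy]-3-formyl-5-iodo-2,6-bis(methoxymethoxy)phenyl}-3-phenylpropanoate | COC(=O)C[C@@H](c1ccccc1)c1c(OCOC)c(I)c(O[C@H](C)C=C)c(C=O)c1OCOC | intermediate
9 | methyl (3S)-3-[(2R,3S)-8-iodo-5,7-bis(methoxymethoxy)-2,3-dimethyl-4-oxochroman-6-yl]-3-phenylpropanoate | COC(=O)C[C@@H](c1ccccc1)c1c(OCOC)c(I)c2O[C@H](C)[C@H](C)C(=O)c2c1OCOC | intermediate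
10 | (R)-lavandulol, (2R)-5-methyl-2-(prop-1-en-2-yl)hex-4-en-1-ol | C=C(C)[C@@H](CC=C(C)C)CO | starting material
11 | (R)-lavandulyl iodide, (5R)-5-(iodomethyl)-2,6-dimethylhepta-2,6-diene | C=C(C)[C@@H](CC=C(C)C)CI | intermediate
12 | (R)-lavandulylzinc iodide (not isolated) | C=C(C)[C@@H](CC=C(C)C)C[Zn]I | intermediate
13 | methyl (3S)-3-[(2R,3S)-5,7-bis(methoxymethoxy)-2,3-dimethyl-8-[(2S)-5-methyl-2-(prop-1-en-2-yl)hex-4-en-1-yl]-4-oxochroman-6-yl]-3-phenylpropanoate | COC(=O)C[C@@H](c1ccccc1)c1c(OCOC)c(C[C@H](CC=C(C)C)C(C)=C)c2O[C@H](C)[C@H](C)C(=O)c2c1OCOC | intermediate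
14 | methyl (3S)-3-[(2R,3S)-5,7-dihydroxy-2,3-dimethyl-8-[(2S)-5-methyl-2-(prop-1-en-2-yl)hex-4-en-1-yl]-4-oxochroman-6-yl]-3-phenylpropanoate | COC(=O)C[C@@H](c1ccccc1)c1c(O)c(C[C@H](CC=C(C)C)C(C)=C)c2O[C@H](C)[C@H](C)C(=O)c2c1O | intermediate
15 | prenyl acetate, 3-methylbut-2-en-1-yl acetate | CC(=O)OCC=C(C)C | starting material
16 | methyl (3S)-3-[(2R,3S,8S)-5-hydroxy-2,3-dimethyl-8-(3-methylbut-2-en-1-yl)-8-[(2S)-5-methyl-2-(prop-1-en-2-yl)hex-4-en-1-yl]-4,7-dioxo-3,4,7,8-tetrahydro-2H-chromen-6-yl]-3-phenylpropanoate | C=C(C)[C@@H](CC=C(C)C)C[C@]1(CC=C(C)C)C(=O)C([C@@H](CC(=O)OC)c2ccccc2)=C(O)C2=C1O[C@H](C)[C@H](C)C2=O | intermediate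
17 | (3S)-3-[(2R,3S,8S)-5-hydroxy-2,3-dimethyl-8-(3-methylbut-2-en-1-yl)-8-[(2S)-5-methyl-2-(prop-1-en-2-yl)hex-4-en-1-yl]-4,7-dioxo-3,4,7,8-tetrahydro-2H-chromen-6-yl]-3-phenylpropanoic acid | C=C(C)[C@@H](CC=C(C)C)C[C@]1(CC=C(C)C)C(=O)C([C@@H](CC(=O)O)c2ccccc2)=C(O)C2=C1O[C@H](C)[C@H](C)C2=O | target

**Step count**

Total: 11 steps. Longest linear sequence: 10 steps (steps 1 to 6 and 8 to 11); step 7 is a one-step side branch.

**Three steps most likely to fail, with fallbacks**

Step 6. The carbene may add too slowly to the di-ortho-substituted, electron-rich aldehyde, or the kinetically formed cis ketone may epimerise at C3 under the amidine base. The fallback sets out from 8 and returns at 9. A base-free, thiol-catalysed radical-chain hydroacylation (tert-dodecanethiol, AIBN, chlorobenzene, 80 °C) closes the ring through the acyl radical in the 6-exo-trig mode, and the primary radical takes hydrogen from the thiol. This should give the chromanone mainly as its trans epimer, methyl (3S)-3-[(2R,3R)-8-iodo-5,7-bis(methoxymethoxy)-2,3-dimethyl-4-oxochroman-6-yl]-3-phenylpropanoate F1. The C3 epimer mixture is converted with LiN(SiMe3)2 and Me3SiCl (THF, −78 °C) into the trimethylsilyl enol ether, methyl (3S)-3-[(2R)-8-iodo-5,7-bis(methoxymethoxy)-2,3-dimethyl-4-(trimethylsilyloxy)-2H-chromen-6-yl]-3-phenylpropanoate F2. Fluoride-triggered kinetic protonation (Bu4NF, AcOH, THF, −78 °C) anti to the pseudo-axial C2 methyl should then return the cis ketone 9.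

Step 10. Alkylation may go to oxygen or to C6, or both faces of C8 may react, because no resident stereocentre is near. The fallback sets out from 14 and returns at 16. It replaces the chiral metal complex by chiral ion-pair control: phase-transfer C-alkylation with prenyl bromide, an N-(9-anthracenylmethyl)cinchonidinium bromide catalyst and solid K3PO4 in toluene at −20 °C, where the tight ion pair in a non-polar medium favours C- over O-alkylation. It makes no new compound.

Step 2. Hydride delivery to the peri-hindered C4 may be slow, so that hydrometalation of the vinyl group or reduction of the lactone carbonyl competes, or facial selectivity may be poor. The fallback sets out from 2 and returns at 4; it forms the benzylic centre by C–C instead of C–H bond formation. Mitsunobu etherification (PPh3, DIAD, THF) of purchased 5,7-dihydroxy-2H-chromen-2-one F3 with 2 gives 7-[(2R)-but-3-en-2-yloxy]-5-hydroxy-2H-chromen-2-one F4. Rhodium-catalysed asymmetric 1,4-addition of phenylboronic acid (Rh(acac)(C2H4)2, (S)-SEGPHOS, dioxane/H2O, 60 °C) then gives lactone 4, now isolated, which is opened to 5 with MeOH and catalytic K2CO3 as in step 2.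

**Further compounds**

F1 | step 6 | methyl (3S)-3-[(2R,3R)-8-iodo-5,7-bis(methoxymethoxy)-2,3-dimethyl-4-oxochroman-6-yl]-3-phenylpropanoate | COC(=O)C[C@@H](c1ccccc1)c1c(OCOC)c(I)c2O[C@H](C)[C@@H](C)C(=O)c2c1OCOC
F2 | step 6 | methyl (3S)-3-[(2R)-8-iodo-5,7-bis(methoxymethoxy)-2,3-dimethyl-4-(trimethylsilyloxy)-2H-chromen-6-yl]-3-phenylpropanoate | COC(=O)C[C@@H](c1ccccc1)c1c(OCOC)c(I)c2O[C@H](C)C(C)=C(O[Si](C)(C)C)c2c1OCOC
F0 | step 10 | none | none
F3 | step 2 | 5,7-dihydroxy-2H-chromen-2-one (purchased starting material of the fallback) | O=C1C=Cc2c(O)cc(O)cc2O1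
F4 | step 2 | 7-[(2R)-but-3-en-2-yloxy]-5-hydroxy-2H-chromen-2-one | O=C1C=Cc2c(O)cc(O[C@H](C)C=C)cc2O1
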